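Atoms are numbered chamigrane-style: C1–C5 form the halogenated ring A (Br on C2; Me and Cl on C3), C6 is the spiro atom and C7–C11 form ring B (C7 methylidene, C8 carbonyl, C10 bromine, C11 gem-dimethyl). The plan rests on cutting ring A at C5–C6 and C1=C2: with C3 as a ketone, ring A is a 4,4-disubstituted cyclohexenone, the Robinson product of methyl vinyl ketone and a ring B aldehyde whose single α-carbon is C6. One amine-catalysed operation forges both bonds, closes ring A and sets the quaternary centre, the racemic aldehyde converging through its enamine. The precursor is racemic 3-bromo-2,2-dimethylcyclohex-3-ene-1-carbaldehyde, whose C10 vinyl bromide replaces a second ketone that would compete later.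

Key step: step 4

Remarks before the steps
- Names use the atom numbers defined above (C14 is the methylidene carbon), not lowest-locant rules; CIP descriptors refer to the drawn structures.
- The spatial arrangement at C6 is the same from 10 to 18; the descriptor reads (6S) in 10–14, (6R) in 15 and (6S) in 16–18 only because substituent priorities change.
- The cinchona-derived primary amine is defined as the pseudoenantiomer that gives the (6S) series.

Step 1
Reactants: 1 2,2-dimethylcyclohexane-1,3-dione
Product: 2 6,6-dimethyl-5-oxocyclohex-1-en-1-yl trifluoromethanesulfonate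
Conditions: KN(SiMe3)2 (1.05 equiv), THF, −78 °C; PhNTf2, −78 → 0 °C
Reagents that add atoms: N-phenylbis(trifluoromethanesulfonimide), O=S(=O)(N(c1ccccc1)S(=O)(=O)C(F)(F)F)C(F)(F)F
Why: Deprotonation of the symmetric dione can only occur away from the quaternary carbon, and O-sulfonylation of that single enolate (enol triflate formation) should give the mono enol triflate, since one equivalent of base makes one enolate.

Step 2
Reactants: 2 6,6-dimethyl-5-oxocyclohex-1-en-1-yl trifluoromethanesulfonate
Product: 3 3-bromo-2,2-dimethylcyclohex-3-en-1-one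
Conditions: Ni(cod)2 (10 mol %), LiBr (2 equiv), DMA/THF, rt
Reagents that add atoms: lithium bromide, [Li+].[Br-]
Why: Nickel-catalysed triflate–halide exchange of enol triflates (oxidative addition to zerovalent nickel, triflate/bromide metathesis, C–Br reductive elimination) should give the vinyl bromide next to the quaternary carbon and leave the unconjugated ketone untouched.

Step 3
Reactants: 3 3-bromo-2,2-dimethylcyclohex-3-en-1-one; 4 (methoxymethyl)triphenylphosphonium chloride
Product: 6 rac-3-bromo-2,2-dimethylcyclohex-3-ene-1-carbaldehyde, via methyl enol ether 5 (not isolated)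
Conditions: Ph3P(CH2OMe)Cl (2.5 equiv), KOt-Bu, THF, 0 °C → rt; then 2 M aq. HCl, THF, rt
Reagents that add atoms: (methoxymethyl)triphenylphosphonium chloride (4), COC[P+](c1ccccc1)(c1ccccc1)c1ccccc1.[Cl-]; water, O
Why: Wittig methoxymethylenation of the hindered ketone and acid hydrolysis of the enol ether is the standard one-carbon homologation to an aldehyde, and the new C6 centre may form racemic because step 4 passes through its enamine.

Step 4
Reactants: 6 rac-3-bromo-2,2-dimethylcyclohex-3-ene-1-carbaldehyde; 7 methyl vinyl ketone
Product: 10 (6S)-10-bromo-11,11-dimethylspiro[5.5]undeca-1,9-dien-3-one, via Michael keto aldehyde 8 (not isolated), via ketol 9 (not isolated)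
Conditions: 9-amino-9-deoxy-epi-quinine or 9-amino-9-deoxy-epi-quinidine (20 mol %, pseudoenantiomer selected for the (6S) enone), PhCO2H (40 mol %), methyl vinyl ketone (2 equiv), toluene, rt → 50 °C
Reagents that add atoms: methyl vinyl ketone (7), CC(=O)C=C
Why: The primary amine condenses with 6 to an enamine whose C1=C6 double bond erases the labile C6 centre, so both enantiomers of 6 become one nucleophile that adds through C6 to the acid-activated enone (C5–C6 bond), and hydrolysis releases keto aldehyde 8. The closest known reaction type is the primary-amine-catalysed asymmetric Robinson annulation of α-branched aldehydes with methyl vinyl ketone to 4,4-disubstituted cyclohex-2-enones. Ring A then closes by a 6-(enolexo)-exo-trig aldol of the methyl ketone carbon C2 onto the aldehyde carbon C1 (ketol 9), and dehydration gives the C1=C2 enone. The only new stereocentre, C6, is set by the catalyst: the enamine nitrogen lies anti to C11Me2 and syn to C7H2, and the cinchona scaffold with its protonated quinuclidine should direct the enone to one face of this single enamine geometry. The step needs facial selectivity and enough reactivity at a carbon flanked by quaternary C11; the size gap between C11Me2 and C7H2 fixes the enamine geometry, the single α-hydrogen excludes regioisomeric enamines, and the vinyl bromide is inert to amine and acid.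

Step 5
Reactants: 10 (6S)-10-bromo-11,11-dimethylspiro[5.5]undeca-1,9-dien-3-one
Product: 12 (2S,6S)-2,10-dibromo-11,11-dimethylspiro[5.5]undec-9-en-3-one, via triethylsilyl enol ether 11 (not isolated)
Conditions: RhCl(PPh3)3 (2 mol %), Et3SiH, toluene, 50 °C; then NBS, THF, 0 °C; then HBr (cat.), AcOH, rt
Reagents that add atoms: N-bromosuccinimide, O=C1CCC(=O)N1Br
Why: Rhodium-catalysed 1,4-hydrosilylation puts hydride on C1 and fixes the enol ether at C2=C3, so electrophilic bromination of the silyl enol ether can only occur at C2, and acid equilibration of the α-bromo ketone through its enol should leave bromine equatorial, cis to C11 and away from the axial C7 methylene (thermodynamic control of C2).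

Step 6
Reactants: 12 (2S,6S)-2,10-dibromo-11,11-dimethylspiro[5.5]undec-9-en-3-one
Product: 13 (2S,3R,6S)-2,10-dibromo-3,11,11-trimethylspiro[5.5]undec-9-en-3-ol
Conditions: CeCl3 (anhydrous), MeMgBr, THF, −78 °C; then H2O, −78 °C → rt
Reagents that add atoms: methylmagnesium bromide, C[Mg]Br
Why: The organocerium reagent made in the flask should add 1,2 to the activated α-bromo ketone without enolisation or halogen loss (organocerium carbonyl addition), equatorial attack trans to bromine being expected to favour the (3R) carbinol, whose C3 configuration is not carried into the target because step 7 ionises this centre.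

Step 7
Reactants: 13 (2S,3R,6S)-2,10-dibromo-3,11,11-trimethylspiro[5.5]undec-9-en-3-ol
Product: 14 (2S,3S,6S)-2,10-dibromo-3-chloro-3,11,11-trimethylspiro[5.5]undec-9-ene
Conditions: HCl (g), CH2Cl2, 0 °C → rt
Reagents that add atoms: hydrogen chloride, Cl
Why: Protonation and ionisation of the tertiary alcohol (SN1 hydrochlorination with neighbouring-halogen control) gives a C3 cation whose lower face is covered by the leaning C2–Br bond and by the departing water, so chloride should enter anti to bromine and give the trans Br/Cl pair with axial methyl, that is (3S).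

Step 8
Reactants: 14 (2S,3S,6S)-2,10-dibromo-3-chloro-3,11,11-trimethylspiro[5.5]undec-9-ene
Product: 15 (2S,3S,6R)-2,10-dibromo-3-chloro-3,11,11-trimethylspiro[5.5]undec-9-en-8-one
Conditions: CrO3, 3,5-dimethylpyrazole, CH2Cl2, −20 °C
Reagents that add atoms: chromium trioxide, O=[Cr](=O)=O
Why: Chromium trioxide–3,5-dimethylpyrazole allylic oxidation should turn C8, the only allylic CH2 of the C9=C10 vinyl bromide (C11 is quaternary), into the ketone, the equatorial alkyl halides of ring A being inert to the oxidant.

Step 9
Reactants: 15 (2S,3S,6R)-2,10-dibromo-3-chloro-3,11,11-trimethylspiro[5.5]undec-9-en-8-one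
Product: 18 (2S,3S,6S)-2,10-dibromo-3-chloro-3,11,11-trimethyl-7-methylidenespiro[5.5]undec-9-en-8-one, via Mannich base 16 (not isolated), via ammonium iodide 17 (not isolated)
Conditions: LiN(SiMe3)2, THF, −78 °C; Me2N=CH2 iodide, −78 °C → rt; then MeI, CH2Cl2, rt; then aq. NaHCO3, rt
Reagents that add atoms: N,N-dimethylmethyleneiminium iodide, C=[N+](C)C.[I-]
Why: Kinetic deprotonation can occur only at C7 (C9 is vinylic, C11 quaternary), the lithium enolate is aminomethylated by the iminium salt (Mannich reaction), and quaternisation followed by base-induced β-elimination of trimethylamine should give the C7=C14 methylidene, while the equatorial C2 bromide and C3 chloride have no antiperiplanar ring hydrogen for E2 loss.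

Compound list
1 | 2,2-dimethylcyclohexane-1,3-dione | CC1(C)C(=O)CCCC1=O | starting material
2 | 6,6-dimethyl-5-oxocyclohex-1-en-1-yl trifluoromethanesulfonate | CC1(C)C(=O)CCC=C1OS(=O)(=O)C(F)(F)F | intermediate
3 | 3-bromo-2,2-dimethylcyclohex-3-en-1-one | CC1(C)C(=O)CCC=C1Br | intermediate
4 | (methoxymethyl)triphenylphosphonium chloride | COC[P+](c1ccccc1)(c1ccccc1)c1ccccc1.[Cl-] | starting material
5 | 1-bromo-5-(methoxymethylidene)-6,6-dimethylcyclohex-1-ene (E/Z mixture, not isolated) | COC=C1CCC=C(Br)C1(C)C | intermediate
6 | rac-3-bromo-2,2-dimethylcyclohex-3-ene-1-carbaldehyde | O=CC1CCC=C(Br)C1(C)C | intermediate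
7 | methyl vinyl ketone | CC(=O)C=C | starting material
8 | (1R)-3-bromo-2,2-dimethyl-1-(3-oxobutyl)cyclohex-3-ene-1-carbaldehyde (not isolated) | C1CC=C(Br)C(C)(C)[C@]1(C=O)CCC(C)=O | intermediate
9 | (6R)-10-bromo-1-hydroxy-11,11-dimethylspiro[5.5]undec-9-en-3-one (C1 epimers, not isolated) | C1CC=C(Br)C(C)(C)[C@]12CCC(=O)CC2O | intermediate
10 | (6S)-10-bromo-11,11-dimethylspiro[5.5]undeca-1,9-dien-3-one | C1CC=C(Br)C(C)(C)[C@]12CCC(=O)C=C2 | intermediate
11 | (6S)-10-bromo-11,11-dimethyl-3-(triethylsilyloxy)spiro[5.5]undeca-2,9-diene (not isolated) | C1CC=C(Br)C(C)(C)[C@]12CCC(O[Si](CC)(CC)CC)=CC2 | intermediate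
12 | (2S,6S)-2,10-dibromo-11,11-dimethylspiro[5.5]undec-9-en-3-one | C1CC=C(Br)C(C)(C)[C@]12CCC(=O)[C@@H](Br)C2 | intermediate
13 | (2S,3R,6S)-2,10-dibromo-3,11,11-trimethylspiro[5.5]undec-9-en-3-ol | C1CC=C(Br)C(C)(C)[C@]12CC[C@](O)(C)[C@@H](Br)C2 | intermediate
14 | (2S,3S,6S)-2,10-dibromo-3-chloro-3,11,11-trimethylspiro[5.5]undec-9-ene | C1CC=C(Br)C(C)(C)[C@]12CC[C@](C)(Cl)[C@@H](Br)C2 | intermediate
15 | (2S,3S,6R)-2,10-dibromo-3-chloro-3,11,11-trimethylspiro[5.5]undec-9-en-8-one | C1C(=O)C=C(Br)C(C)(C)[C@]12CC[C@](C)(Cl)[C@@H](Br)C2 | intermediate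
16 | (2S,3S,6S)-2,10-dibromo-3-chloro-7-[(dimethylamino)methyl]-3,11,11-trimethylspiro[5.5]undec-9-en-8-one (C7 epimers, not isolated) | C1(CN(C)C)C(=O)C=C(Br)C(C)(C)[C@]12CC[C@](C)(Cl)[C@@H](Br)C2 | intermediate
17 | [(2S,3S,6S)-2,10-dibromo-3-chloro-3,11,11-trimethyl-8-oxospiro[5.5]undec-9-en-7-yl]methyl-trimethylammonium iodide (C7 epimers, not isolated) | C1(C[N+](C)(C)C)C(=O)C=C(Br)C(C)(C)[C@]12CC[C@](C)(Cl)[C@@H](Br)C2.[I-] | intermediate
18 | (2S,3S,6S)-2,10-dibromo-3-chloro-3,11,11-trimethyl-7-methylidenespiro[5.5]undec-9-en-8-one | C=C1C(=O)C=C(Br)C(C)(C)[C@]12CC[C@](C)(Cl)[C@@H](Br)C2 | target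

Total step count: 9. Longest linear sequence: 9 steps (1 → 18).

Steps most likely to fail

Step 4. Bond formation at an enamine carbon flanked by quaternary C11 may be slow, and the catalyst may distinguish the two enamine faces poorly, so conversion or enantiomeric purity may fall short. Fallback (stoichiometric chiral auxiliary in place of catalysis): setting out from aldehyde 6, condensation with (R)-1-phenylethylamine (toluene, 4 Å MS) gives the chiral aldimine F1. Its secondary enamine tautomer adds to methyl vinyl ketone 7 (THF, 40 °C, auxiliary-controlled Michael addition) to give the adduct imine F2. Aqueous acetic acid releases keto aldehyde 8, and KOH in methanol closes and dehydrates it through ketol 9 to enone 10, where the route is rejoined. The amine enantiomer is chosen to give the (R) adduct.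

Step 7. Chloride may be captured on the bromine face, giving the cis Br/Cl epimer at C3, or the C3 cation may lose a proton to an alkene instead of taking chloride. Fallback (front-side delivery from the epimeric carbinol in place of cation capture): setting out from bromo ketone 12, precomplexation with MeAl(OAr)2 (Ar = 2,6-di-tert-butyl-4-methylphenyl) and addition of MeLi (toluene, −78 °C) delivers methyl axially and should give the (2S,3S,6S) carbinol F3 with equatorial hydroxyl. SOCl2 in ether then forms the chlorosulfite F4, which collapses with internal return of chloride and retention (SNi) to bromochloride 14.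

Step 8. Oxidation through the delocalised C8–C9–C10 allyl intermediate may end at C10 with loss of the vinylic bromine, or hydrogen abstraction next to the electron-poor alkene may stall. Fallback (allylic halogenation and oxidation of the halide in place of direct C–H oxidation): setting out from 14, Wohl–Ziegler bromination (NBS, (PhCO2)2 cat., PhCF3, 80 °C) gives the C8 allylic bromide F5, and Kornblum oxidation (DMSO, NaHCO3, 60 °C) converts it into enone 15.

Further compounds
F1 | step 4 | N-[(R)-1-phenylethyl] aldimine of rac-6 | C[C@@H](N=CC1CCC=C(Br)C1(C)C)c1ccccc1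
F2 | step 4 | N-[(R)-1-phenylethyl] aldimine of (1R)-keto aldehyde 8 | C[C@@H](N=C[C@@]1(CCC(C)=O)CCC=C(Br)C1(C)C)c1ccccc1
F3 | step 7 | (2S,3S,6S)-2,10-dibromo-3,11,11-trimethylspiro[5.5]undec-9-en-3-ol | C1CC=C(Br)C(C)(C)[C@]12CC[C@](C)(O)[C@@H](Br)C2
F4 | step 7 | chlorosulfite of F3 | C1CC=C(Br)C(C)(C)[C@]12CC[C@](C)(OS(=O)Cl)[C@@H](Br)C2
F5 | step 8 | (2S,3S,6R)-2,8,10-tribromo-3-chloro-3,11,11-trimethylspiro[5.5]undec-9-ene (C8 epimers) | C1C(Br)C=C(Br)C(C)(C)[C@]12CC[C@](C)(Cl)[C@@H](Br)C2
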